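We start with the easy step, reading the plateaus.

| flask | substrate | gas | remark | time |
|---|---|---|---|---|
| amber | 28 mM (fed, over 15 h) | 8.2 mM (held) | run made earlier |  |
| grey | 44 mM (fed, over 15 h) | 8.2 mM (held) | run made earlier |  |
| Friday's | 20 mM | 8.2 mM | everything together at the start | 8.0 d |
| Saturday's | 20 mM (fed, over 15 h) | 8.2 mM (held) |  | 8.0 d |

- amber (time / d: target / %, substrate / %): 1.04: 80, 2; 2.00: 81, 0; 3.00: 85, 0; 4.00: 80, 3; 5.00: 85, 1; 6.00: 85, 2
- grey (time / d: target / %, substrate / %): 0.417: 29, 37; 1.25: 75, 1; 2.50: 78, 0; 4.00: 78, 0; 5.00: 77, 0; 6.00: 82, 0

(standard deviation of a reading: 2 percentage points)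

- at the start none of the gas is in solution
- percentages count the whole charge, also what has not yet gone in

- the flask that ends with the higher amount of target, in percent of the substrate charged, or "neither" when 2 percentage points or less lies between them (Friday's / Saturday's / neither)
- final target, as a percentage of the substrate charged, in Friday's
- final target, as a percentage of the substrate charged, in Saturday's

In both earlier runs, the target readings stay level within their scatter once the substrate reads no more than 3% of the charge. Averaged from 2.00 d on, amber reads 83.2%, and averaged from 2.50 d on, grey reads 78.8%. So 16.0 mM of extra charge costs 4.4 percentage points in these readings.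

Our bench rule is the loading penalty, the fraction of the charge lost as yield for each mM of charge, with the dosing time and the held gas as in these two runs: 0.00278 mM⁻¹. It is read from readings good to 2 points, so it is rough. Carried down from amber to the 20 mM of Saturday's semi-batch feed, it gives us 85.4%.

The rule stops at Friday's, which has no feed. At 0.417 d grey had received 66.7% of its charge, yet 37% of the charge stood as substrate, a [substrate] of 16.3 mM. Friday's opens at 20 mM, 1.23 times that reading. So we place Friday's at or under grey's 78.8%, and Saturday's ahead by more than the margin.

The forecast names Saturday's, with 80% for Friday's, above our ceiling, and 87% for Saturday's, above our figure. Its ground for Friday's: “Any gas lag at the start, since none is dissolved, leaves substrate concentrated”.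

The flasks give 77.0% in Friday's and 86.0% in Saturday's, so Saturday's ends ahead by 9 points.

    substrate → intermediate (k = 9.91 × 10⁻⁶ s⁻¹)
    reagent + intermediate → side product (k = 0.00516 M⁻¹ s⁻¹)
    substrate + reagent → target (k = 0.0187 M⁻¹ s⁻¹)
    2 reagent → self-condensation product (k = 0.00338 M⁻¹ s⁻¹)
    gas ⇌ reagent, rate k5*(csat - [reagent]) (kL = 7.02 × 10⁻⁵ s⁻¹)

At the end of Saturday's feed, at 0.625 d, substrate stood at 26.6% of the charge, or 5.32 mM. The penalty's 85.4% lies 0.60 points under Saturday's result. Carried up from grey to a neighbouring flask, Saturday's with 80 mM of substrate, the penalty gives 68.7%, and that flask ends at 65.8%.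

The data stem from a simulated flask for an exercise; the scatter is artificial.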